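## Retrosynthetic overview

1. Target 6 ⇒ copalyl acetate 5: the C17–O bond is made by a transpositional allylic C–H acetoxylation of the exocyclic 8(17)-alkene, which moves the alkene to C7=C8.
2. 5 ⇒ 4: the 8(17)-alkene comes from dehydroacetoxylation of the tertiary 8α-acetate.
3. 4 ⇒ 3: the C15–O bond and the 13E alkene come from a [3,3] transposition of the tertiary allylic acetate.
4. 3 ⇒ sclareol 1 by acetylation. No ring is formed: rings A and B (trans-decalin) and the stereocentres C5, C9 and C10 are taken intact from sclareol.

Assumption: labdane numbering is used throughout; organopalladium species bound to the catalyst are described in the Why lines and carry no compound number.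

## Route

Step 1
Reactants: 1 sclareol [(13R)-labd-14-ene-8α,13-diol]
Product: 3 sclareol diacetate [(13R)-labd-14-ene-8α,13-diyl diacetate], via 13-O-acetylsclareol 2 (not isolated)
Conditions: AcCl, PhNMe2, CH2Cl2, 0 °C → rt
Reagents that add atoms: acetyl chloride, CC(=O)Cl
Why: O-acylation of both tertiary alcohols with an acyl chloride and an aniline base (the less hindered allylic C13–OH reacts first); no C–O bond at a stereocentre is broken, so C8 and C13 keep their configuration.

Step 2
Reactants: 3 sclareol diacetate
Product: 4 (13E)-labd-13-ene-8α,15-diyl diacetate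
Conditions: PdCl2(MeCN)2 (5 mol%), THF, rt
Reagents that add atoms: none
Why: Overman-type [3,3] allylic acetate rearrangement catalysed by divalent palladium forms the C15–O bond; the chair-like 1,3-dioxan-2-ylium intermediate places the bulky decalinylethyl chain equatorial, so anti loss of palladium and oxygen gives mainly the 13E alkene (the minor 13Z isomer is removed on AgNO3-impregnated silica), and the C8 acetate, having no alkene, is inert.

Step 3
Reactants: 4 (13E)-labd-13-ene-8α,15-diyl diacetate
Product: 5 copalyl acetate [(13E)-labda-8(17),13-dien-15-yl acetate]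
Conditions: NaHCO3, DMSO, 150 °C
Reagents that add atoms: none
Why: Dehydroacetoxylation of the tertiary equatorial 8α-acetate (ester-pyrolysis-type elimination through a tight ion pair, helped by relief of the C17/C20 diaxial methyl strain) takes the most accessible hydrogen from the C17 methyl and gives the exocyclic alkene as the major isomer (minor 7-ene and 8-ene isomers are removed on AgNO3-impregnated silica); the primary allylic acetate and C5, C9, C10 are untouched.

Step 4
Reactants: 5 copalyl acetate
Product: 6 target, (13E)-labda-7,13-diene-15,17-diyl diacetate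
Conditions: Pd(OAc)2 (10 mol%), p-benzoquinone (2 equiv), DMSO/AcOH (1:1), 4 Å MS, 45 °C
Reagents that add atoms: acetic acid, CC(=O)O
Why: Proposed new method: sulfoxide-promoted palladium allylic C–H acetoxylation carried over from monosubstituted alkenes to an exocyclic 1,1-disubstituted alkene – Pd(OAc)2 (divalent palladium) binds the unhindered, electron-rich 8(17)-methylene in preference to the trisubstituted, acetoxy-deactivated 13-ene; acetate-assisted cleavage of the axial C7–H (a ring CH2, favoured over the hindered tertiary C9–H) gives an η3-allyl over C7–C8–C17; outer-sphere acetate attack at the open CH2 terminus forms the primary C17–O bond and leaves the alkene at C7=C8 (the more substituted isomer); benzoquinone returns zerovalent palladium to divalent palladium; no stereocentre is formed or touched; the closest known reaction types are the linear-selective DMSO/benzoquinone allylic C–H acetoxylation of terminal alkenes and the stoichiometric formation of η3-allylpalladium complexes from methylenecycloalkanes, which nucleophiles capture at the CH2 terminus.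

## Compound list

1 | sclareol, (13R)-labd-14-ene-8α,13-diol | C=C[C@](C)(O)CC[C@H]1[C@](C)(O)CC[C@H]2C(C)(C)CCC[C@]12C | starting material
2 | 13-O-acetylsclareol, (13R)-8α-hydroxylabd-14-en-13-yl acetate | C=C[C@](C)(OC(C)=O)CC[C@H]1[C@](C)(O)CC[C@H]2C(C)(C)CCC[C@]12C | intermediate
3 | sclareol diacetate, (13R)-labd-14-ene-8α,13-diyl diacetate | C=C[C@](C)(OC(C)=O)CC[C@H]1[C@](C)(OC(C)=O)CC[C@H]2C(C)(C)CCC[C@]12C | intermediate
4 | (13E)-labd-13-ene-8α,15-diyl diacetate | CC(=O)OC/C=C(\C)CC[C@H]1[C@](C)(OC(C)=O)CC[C@H]2C(C)(C)CCC[C@]12C | intermediate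
5 | copalyl acetate, (13E)-labda-8(17),13-dien-15-yl acetate | CC(=O)OC/C=C(\C)CC[C@H]1C(=C)CC[C@H]2C(C)(C)CCC[C@]12C | intermediate
6 | CNP0257931.1, (13E)-labda-7,13-diene-15,17-diyl diacetate | CC(=O)OC/C=C(\C)CC[C@H]1C(COC(C)=O)=CC[C@H]2C(C)(C)CCC[C@]12C | target

## Step count and risks

Total step count: 4. Longest linear sequence: 4 steps (1 → 3 → 4 → 5 → 6).

Steps most likely to fail:

**Step 4 (proposed new C–H acetoxylation).** The exocyclic alkene may bind palladium too weakly, or acetate may attack C7 instead of C17, or some 8-ene isomer may form. The fallback uses known chemistry, sets out from 5 and comes back at 6. Catalytic SeO2 with t-BuOOH in CH2Cl2 at rt (Riley-type ene/[2,3] allylic hydroxylation, selective for the exocyclic alkene because the 13-ene is deactivated by its allylic acetate) gives (13E)-7α-hydroxylabda-8(17),13-dien-15-yl acetate F1. The rhenium-oxo catalyst Ph3SiOReO3 in Et2O at 0 °C then effects the 1,3-transposition of the allylic alcohol, moving the hydroxyl from C7 to C17 and the alkene into the ring, to give (13E)-17-hydroxylabda-7,13-dien-15-yl acetate F2. Ac2O, pyridine and DMAP give 6.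

**Step 3 (regioselectivity of the elimination).** The ratio of exocyclic to endocyclic alkene may be too low for clean separation. The fallback sets out from 4 and comes back at 5, replacing acetate thermolysis by an anti E2 elimination of the free alcohol. KOH in MeOH at reflux cleaves both esters to (13E)-labd-13-ene-8α,15-diol F3. Ac2O and pyridine at rt acetylate only the primary hydroxyl to give (13E)-8α-hydroxylabd-13-en-15-yl acetate F4. SOCl2 and pyridine in CH2Cl2 at −78 °C then eliminate through the equatorial 8α-chlorosulfite, for which only the C17 methyl hydrogens can be anti-periplanar, giving 5.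

**Step 2 (E/Z ratio of the rearrangement).** Linalyl-type acetates can give only modest E selectivity (about 2:1 to 4:1), which costs material. The fallback sets out from 4 as its E/Z mixture and comes back at 4 as the pure 13E isomer, resetting the geometry by olefination. Ozonolysis (O3, CH2Cl2/MeOH, −78 °C; Me2S) converts both isomers into 8α-acetoxy-14,15-dinorlabdan-13-one F5. Horner–Wadsworth–Emmons olefination with (EtO)2P(O)CH2CO2Et and NaH in DME gives ethyl (13E)-8α-acetoxylabd-13-en-15-oate F6, whose minor Z isomer separates easily on silica as a conjugated ester. i-Bu2AlH (2.2 equiv, CH2Cl2, −78 °C) reduces the enoate while sparing the hindered tertiary acetate, giving (13E)-15-hydroxylabd-13-en-8α-yl acetate F7. AcCl and PhNMe2 return 4; any over-reduced diol is re-acetylated in the same operation.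

## Further compounds

F1 | step 4 | (13E)-7α-hydroxylabda-8(17),13-dien-15-yl acetate | CC(=O)OC/C=C(\C)CC[C@H]1C(=C)[C@H](O)C[C@H]2C(C)(C)CCC[C@]12C
F2 | step 4 | (13E)-17-hydroxylabda-7,13-dien-15-yl acetate | CC(=O)OC/C=C(\C)CC[C@H]1C(CO)=CC[C@H]2C(C)(C)CCC[C@]12C
F3 | step 3 | (13E)-labd-13-ene-8α,15-diol | OC/C=C(\C)CC[C@H]1[C@](C)(O)CC[C@H]2C(C)(C)CCC[C@]12C
F4 | step 3 | (13E)-8α-hydroxylabd-13-en-15-yl acetate | CC(=O)OC/C=C(\C)CC[C@H]1[C@](C)(O)CC[C@H]2C(C)(C)CCC[C@]12C
F5 | step 2 | 8α-acetoxy-14,15-dinorlabdan-13-one | CC(=O)CC[C@H]1[C@](C)(OC(C)=O)CC[C@H]2C(C)(C)CCC[C@]12C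
F6 | step 2 | ethyl (13E)-8α-acetoxylabd-13-en-15-oate | CCOC(=O)/C=C(\C)CC[C@H]1[C@](C)(OC(C)=O)CC[C@H]2C(C)(C)CCC[C@]12C
F7 | step 2 | (13E)-15-hydroxylabd-13-en-8α-yl acetate | OC/C=C(\C)CC[C@H]1[C@](C)(OC(C)=O)CC[C@H]2C(C)(C)CCC[C@]12C
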